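The stirred, closed vessel held solid substrate under a held gas, and target and its crystals appeared in it.

| flask | solid substrate | gas | remark | time |
|---|---|---|---|---|
| red | 5 mM | 0.52 mM (held) | run made earlier |  |
| flask | 10 mM | 0.52 mM (held) |  | 10 d |

red run (percent of the solid substrate charged)

| time / h | target / % | crystals / % |
|---|---|---|
| 4.00 | 20 | 7 |
| 12.0 | 57 | 48 |
| 20.0 | 96 | 91 |
| 30.0 | 101 | 90 |
| 50.0 | 99 | 90 |

(each reading ± 1.5 percentage points)

- target is meant together with its crystals
- solid, in amounts per volume of the solution: solid substrate, crystals
- the numbers in the tables scatter by 1.5 percentage points (one standard deviation)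
- at the start none of the solid substrate is in solution
- at the start none of the gas is in solution
- dissolved substrate means what is dissolved; the solid is not counted in it

- the target and crystals together standing at 10 d, as a percentage of the solid substrate charged
- concentration of dissolved substrate in solution at 10 d, in percent of saturation

In the red run the target climbed at a steady, zero-order rate r of 0.237 mM h⁻¹ between 4.00 h and 20.0 h, then stopped. I carried one quantity: the clearance time t_c, the charge divided by r, which is 42.1 h for this flask if r holds. About 5.70 clearance times fit into 10 d, so I expected dissolved substrate near 0% of saturation.

From above, the charge bounds the yield at 100%. From below, the red fall of 2 percentage points between 30.0 h and 50.0 h, though each reading scatters by 1.5 points, stretched over the remaining 198 h, gave a crude 80.2%. But the crystals of the red run stood flat, so I assumed that what was at risk was the uncrystallised target, read there as 0.550 mM. Taking the same amount for this flask put my estimated floor at 94.5%.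

The forecast gave 99% (90% to 102%) and 1% of saturation (0% to 10%), reasoning that “Doubling the solid should leave the rate unchanged”. Its 99% lay inside my bracket.

The flask gave 96.6% and 0% of saturation, so both forecast values held, and its yield stood above my floor, inside the bracket.

    solid substrate ⇌ dissolved substrate, rate k1*(cs1 - [dissolved substrate]) while solid is left; crystals form when [dissolved substrate] > cs1 (solubility = 6.10 mM, k = 0.0420 h⁻¹)
    dissolved substrate + reagent → target (k = 6200 M⁻¹ h⁻¹)
    crystals ⇌ target, rate k3*(cs3 - [target]) while solid is left; crystals form when [target] > cs3 (solubility = 0.370 mM, k = 2.30 h⁻¹)
    gas ⇌ reagent, rate k4*(csat - [reagent]) (kL = 8.20 h⁻¹)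
    target ⇌ isomer of the product (K = 1.10, k = 0.00810 h⁻¹)

The relaxation half-life of the conversion of dissolved target into isomer of the product, 1.87 d, is shorter than the 10 d. Yet at 10.0 d the flask held 3.43% isomer of the product beside 96.6% target, of which 92.9% stood as crystals.

The neighbour flask read at 4.0 d has 2.28 clearance times behind it, so t_c expects its solid substrate consumed. It shows 0% left and 97.8% target and crystals.

The numbers in the tables are calculated with constants of no real substance; noise was put on by code.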